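Which flask ends with the most target, and does target stand still once its peak is past?

| flask | solid substrate | temperature | remark | time |
|---|---|---|---|---|
| cedar | 0.040 M | 20 °C | run made earlier |  |
| zeta | 0.020 M |  | at 60 °C until 12 h, from then on at 20 °C | 2.5 d |
| gamma | 0.020 M | 20 °C |  | 2.5 d |
| delta | 0.020 M | 60 °C |  | 2.5 d |
| alpha | 0.020 M | 40 °C |  | 2.5 d |

- cedar (time / h: target / %, solid substrate / %): 4.00: 50.0, 43.4; 8.00: 81.2, 0; 10.0: 75.8, 0.3; 15.0: 70.1, 0; 20.0: 67.9, 0.3

(readings scatter by 0.5 percentage points)

- given per volume of solution although it is solid: solid substrate
- at the start none of the solid substrate is in solution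
- what has only dissolved of solid substrate counts as not reacted
- the earlier runs do not show what temperature does; that part of a forecast is a guess

- the flask that comes out highest in amount of target, in percent of the solid substrate charged, or "all alike" when all lie within 1.5 percentage points (zeta / gamma / delta / alpha / all alike)
- target at the end, in percent of the solid substrate charged, zeta
- target at the end, in percent of the solid substrate charged, gamma
- target at the end, in percent of the solid substrate charged, delta
- target at the end, in percent of the solid substrate charged, alpha

Two of us read the cedar run differently. Target reaches 81.2% at 8.00 h, then falls to 67.9% at 20.0 h. Per hour, the fall shrinks from one pair of readings to the next: 0.0270 /h, then 0.0114 /h, then 0.00440 /h of the charge.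

The forecast reads this as a fall that is ending: “A plateau suggests a reversible loss rather than simple decay.” That is thermodynamic control, a balance that stays once reached. It gives 72% for gamma, 71.5% for zeta, 69% for delta and 71% for alpha, with gamma highest. For zeta, gamma and delta this is in effect the last cedar reading taken over.

I hold that a fall can slow without stopping, so I replace the curve by its mean and check what that costs. From the peak to the last reading, the cedar run loses a mean 0.0111 /h of the charge per hour. Over the last stretch, from 15.0 h, the readings give 0.00440 /h, which is less than the mean but is not zero. Their ratio is 0.397, and I call it the bend: the share of its mean pace that a falling curve keeps in its last stretch.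

I assume that the loss needs two dissolved partners, so that the pace, as a fraction of the charge, goes with the charge. Gamma has half of the cedar charge, so I halve the pace. I start gamma at the cedar peak and run it at the halved mean until 20.0 h, then at the bend times that pace until 2.5 d. This gives 65.8%, my own number and lower than the forecast's. The runs do not show what temperature does, so I merely guess that the warmer flasks end lower.

The flasks give 67.8% for gamma, 51.4% for zeta, 50.2% for delta and 52.2% for alpha, so gamma is highest. The forecast stands 19 percentage points too high for delta. Its plateau does appear in delta, where target reads 50.4% at 1.25 d and 50.0% at 25.0 d.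

    solid substrate ⇌ starting material, rate k1*(cs1 - [starting material]) while solid is left; crystals form when [starting material] > cs1 (solubility = 16.0 mM, k = 0.390 /h)
    starting material ⇌ target + by-product (K = 0.340 M, k = 5.40 /h, Ea = 84.0 kJ/mol, ΔH = −35.0 kJ/mol)
    starting material ⇌ dormant form (K = 0.580, k = 0.0210 /h, Ea = 109 kJ/mol, ΔH = −67.0 kJ/mol)
    starting material + by-product → side product (k = 16.0 /M/h, Ea = 75.0 kJ/mol)
    (constants at 20 °C)

Gamma did not stand still: target went from 74.7% at 1.25 d to 67.8% at 2.50 d, a mean of 0.00232 /h of the charge per hour. Now leave gamma longer. The bend times that pace, run from 2.5 d to 6.0 d and taken from 67.8%, gives 60.0%. The flask gamma left until 6.0 d holds 60.5% target.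

(The data were computed for an exercise, noise included.)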